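**Strategy.** Everything rests on cutting the bond between the benzylic CH2 on C3 of the chromone and the para carbon of the anisole ring. The array CH2–C3=C2–O1 of the 4-pyranone ring is the transposed form of an exocyclic enone. A Mizoroki–Heck arylation of a 3-methylidenechroman-4-one with 4-iodoanisole therefore forms this bond and, by loss of the C2–H next to O1, moves the double bond into the ring. Coupling and aromatisation of the pyranone happen in one operation, with no CH2–X or CH2–metal handle. The precursor is a non-aromatic chromanone that already carries 5-OMe, 6-Me, free 7-OH and 8-CHO. It is built in four steps from 2-methylphloroglucinol, and the formyl group steers the O-methylation.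

Key step: step 5

Remark: the target has no stereocentre and no configurationally defined double bond, so it is achiral and its constitution alone defines the compound to be made.

Step 1
Reactants: 1 2-methylbenzene-1,3,5-triol
Product: 3 2,4,6-trihydroxy-3-methylbenzaldehyde, via iminium chloride 2 (not isolated)
Conditions: POCl3 (1.1 equiv), DMF (1.2 equiv), EtOAc, 0 °C to rt; then H2O, 50 °C
Reagents that add atoms: N,N-dimethylformamide CN(C)C=O; water O
Why: Vilsmeier–Haack formylation: the two open ring carbons of 1 are equivalent by symmetry, and the iminium salt 2 deactivates the ring against a second attack until water hydrolyses it to the aldehyde.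

Step 2
Reactants: 3 2,4,6-trihydroxy-3-methylbenzaldehyde
Product: 4 2,6-dihydroxy-4-methoxy-3-methylbenzaldehyde
Conditions: Me2SO4 (1.0 equiv), K2CO3 (1.0 equiv), acetone, 0 °C to rt
Reagents that add atoms: dimethyl sulfate COS(=O)(=O)OC
Why: Williamson-type O-methylation under stoichiometric control: the 4-OH para to the formyl group is the most acidic hydroxyl and the only one not tied up in a hydrogen bond to the C=O, and the hard electrophile favours O- over C-alkylation of the phloroglucinol core.

Step 3
Reactants: 4 2,6-dihydroxy-4-methoxy-3-methylbenzaldehyde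
Product: 5 3-acetyl-2,6-dihydroxy-4-methoxy-5-methylbenzaldehyde
Conditions: Ac2O (1.2 equiv), BF3·OEt2 (3 equiv), 70 °C; then H2O, 50 °C
Reagents that add atoms: acetic anhydride CC(=O)OC(C)=O
Why: Friedel–Crafts C-acylation (with Fries transfer of any O-acetate) at the only free ring carbon, which lies ortho to OH and OMe and para to the second OH, in line with the second acylation of monoacylphloroglucinols under the same conditions, while BF3 is too mild to cleave the aryl methyl ether.

Step 4
Reactants: 5 3-acetyl-2,6-dihydroxy-4-methoxy-5-methylbenzaldehyde
Product: 8 7-hydroxy-5-methoxy-6-methyl-3-methylidene-4-oxochromane-8-carbaldehyde, via aryl vinyl ketone 6 (not isolated), via chromanone 7 (not isolated)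
Conditions: (CH2O)n (5 equiv), i-Pr2NH·TFA (1 equiv), TFA (10 mol %), THF, reflux; product used without storage
Reagents that add atoms: formaldehyde (as paraformaldehyde) C=O
Why: Mannich-type α-methylenation of the methyl ketone gives 6, its 2-OH (the only hydroxyl within reach of the enone) closes the ring by 6-endo-trig oxa-Michael addition to 7, and a second α-methylenation at C3 gives 8, while the fully substituted benzene ring leaves formaldehyde no aromatic carbon to attack.

Step 5
Reactants: 8 7-hydroxy-5-methoxy-6-methyl-3-methylidene-4-oxochromane-8-carbaldehyde; 9 4-iodoanisole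
Product: 11 7-hydroxy-5-methoxy-3-(4-methoxybenzyl)-6-methyl-4-oxo-4H-chromene-8-carbaldehyde, via benzylidene isomer 10 (not isolated)
Conditions: Pd(OAc)2 (5 mol %), KOAc (3 equiv), DMF, N2, 80 °C, 8 added over 2 h to 9 (1.5 equiv); then 110 °C
Reagents that add atoms: none
Why: Oxidative addition of 9 to Pd(0) is followed by syn-carbopalladation of the exocyclic C3=CH2 bond of 8, in which the aryl group goes to the unsubstituted β-carbon of the enone (this makes the CH2–aryl bond) and palladium goes to C3 as a C-bound enolate. syn-β-Hydride elimination of the C2–H, which is α to O1 and of the kind palladium prefers in Heck arylations of allylic alcohols, gives 11 directly, whereas elimination of a benzylic hydrogen gives 10, which H–Pd–OAc takes back to the same C3–Pd intermediate (H to the β-carbon, Pd α to C=O) until the material has drained into 11, the thermodynamic sink owing to the cyclic conjugation of the 4-pyranone. The closest known reaction type is the Mizoroki–Heck arylation of exocyclic α-methylene lactones under Pd(OAc)2/KOAc, which gives the α-benzyl endocyclic isomers. No ring is closed and no stereocentre remains, since the palladium-bearing C3 becomes sp2 again. The step needs terminal regioselectivity of insertion, secured by the 1,1-disubstituted and polarised alkene, and arylation faster than dimerisation or double-bond migration of 8, secured by slow addition of 8 to an excess of 9. It also needs the 7-OH/8-CHO pair to stay untouched, which the weak acetate base, the internal hydrogen bond and the fully substituted ring should secure.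

**Compound list**
1 | 2-methylbenzene-1,3,5-triol (2-methylphloroglucinol) | Cc1c(O)cc(O)cc1O | starting material
2 | dimethyl[(2,4,6-trihydroxy-3-methylphenyl)methylidene]ammonium chloride | C[N+](C)=Cc1c(O)cc(O)c(C)c1O.[Cl-] | intermediate
3 | 2,4,6-trihydroxy-3-methylbenzaldehyde | Cc1c(O)cc(O)c(C=O)c1O | intermediate
4 | 2,6-dihydroxy-4-methoxy-3-methylbenzaldehyde | COc1cc(O)c(C=O)c(O)c1C | intermediate
5 | 3-acetyl-2,6-dihydroxy-4-methoxy-5-methylbenzaldehyde | CC(=O)c1c(O)c(C=O)c(O)c(C)c1OC | intermediate
6 | 3-acryloyl-2,6-dihydroxy-4-methoxy-5-methylbenzaldehyde | C=CC(=O)c1c(O)c(C=O)c(O)c(C)c1OC | intermediate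
7 | 7-hydroxy-5-methoxy-6-methyl-4-oxochromane-8-carbaldehyde | COc1c(C)c(O)c(C=O)c2OCCC(=O)c12 | intermediate
8 | 7-hydroxy-5-methoxy-6-methyl-3-methylidene-4-oxochromane-8-carbaldehyde | COc1c(C)c(O)c(C=O)c2OCC(=C)C(=O)c12 | intermediate
9 | 4-iodoanisole (1-iodo-4-methoxybenzene) | COc1ccc(I)cc1 | starting material
10 | (E)-7-hydroxy-5-methoxy-3-(4-methoxybenzylidene)-6-methyl-4-oxochromane-8-carbaldehyde | COc1ccc(/C=C2\COc3c(C=O)c(O)c(C)c(OC)c3C2=O)cc1 | intermediate
11 | 7-hydroxy-5-methoxy-3-(4-methoxybenzyl)-6-methyl-4-oxo-4H-chromene-8-carbaldehyde | COc1ccc(Cc2coc3c(C=O)c(O)c(C)c(OC)c3c2=O)cc1 | target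

Total step count: 5. Longest linear sequence: 5 (1 to 11).

**Steps most likely to fail**

Step 5. The exocyclic double bond of 8 may migrate into the ring, or 8 may dimerise by hetero-Diels–Alder reaction, before it is arylated. β-Hydride elimination may also halt at the exocyclic alkene. The fallback separates bond formation from placement of the double bond and sets out from 8. Rhodium(I)-catalysed 1,4-addition of 4-methoxyphenylboronic acid ([Rh(cod)OH]2, dioxane/H2O, rt to 40 °C) should form the same CH2–aryl bond under mild conditions. It should give racemic 7-hydroxy-5-methoxy-3-(4-methoxybenzyl)-6-methyl-4-oxochromane-8-carbaldehyde F1. Dehydrogenation with catalytic I2 in DMSO at 110 °C (α-iodination at C3, then anti elimination of HI across C2–C3) removes the transient stereocentre and comes back to the route at 11.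

Step 4. The vinyl ketone and the exocyclic enone may oligomerise in the hot medium, or the second methylenation may stay incomplete. The fallback brings the C3=CH2 unit in from the start and closes the ring at C4–C4a instead. It sets out from 4 and so also bypasses 5. O-Alkylation of the less hindered 6-OH with methyl 2-(bromomethyl)acrylate (K2CO3, acetone) should give methyl 2-[(2-formyl-3-hydroxy-5-methoxy-4-methylphenoxy)methyl]prop-2-enoate F2. Saponification (LiOH, THF/H2O) should give 2-[(2-formyl-3-hydroxy-5-methoxy-4-methylphenoxy)methyl]prop-2-enoic acid F3. Intramolecular Friedel–Crafts acylation (TFAA, CH2Cl2, reflux) at the only free ring carbon comes back to the route at 8.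

Step 3. Acetylation may stop at oxygen, the formyl group may be masked as its acylal or lost by ipso-protonation, and the methyl ether next to the new ketone may be cleaved. The fallback replaces electrophilic acylation by cross-coupling and sets out from 4. Iodination of the free ring carbon (NIS, MeCN, 0 °C) should give 2,6-dihydroxy-3-iodo-4-methoxy-5-methylbenzaldehyde F4. Stille coupling with tributyl(1-ethoxyvinyl)stannane (PdCl2(PPh3)2, dioxane, 90 °C) should give 3-(1-ethoxyethenyl)-2,6-dihydroxy-4-methoxy-5-methylbenzaldehyde F5. Dilute HCl in THF hydrolyses the enol ether and comes back to the route at 5.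

**Further compounds**
F1 | step 5 | racemic 7-hydroxy-5-methoxy-3-(4-methoxybenzyl)-6-methyl-4-oxochromane-8-carbaldehyde | COc1ccc(CC2COc3c(C=O)c(O)c(C)c(OC)c3C2=O)cc1
F2 | step 4 | methyl 2-[(2-formyl-3-hydroxy-5-methoxy-4-methylphenoxy)methyl]prop-2-enoate | COC(=O)C(=C)COc1cc(OC)c(C)c(O)c1C=O
F3 | step 4 | 2-[(2-formyl-3-hydroxy-5-methoxy-4-methylphenoxy)methyl]prop-2-enoic acid | OC(=O)C(=C)COc1cc(OC)c(C)c(O)c1C=O
F4 | step 3 | 2,6-dihydroxy-3-iodo-4-methoxy-5-methylbenzaldehyde | COc1c(I)c(O)c(C=O)c(O)c1C
F5 | step 3 | 3-(1-ethoxyethenyl)-2,6-dihydroxy-4-methoxy-5-methylbenzaldehyde | CCOC(=C)c1c(O)c(C=O)c(O)c(C)c1OC
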